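**Retrosynthetic overview** (tetralin numbering: C1 = CH–aryl, C2 = CH–CH2OSO3H, C3 = CH–CH2OH, C4 = CH2, fused ring C4a–C8a with 6‑OMe, 7‑OH, 8‑OMe)

- Target ⇐ O‑sulfation of C2–CH2OH and global deprotection ⇐ hydroxyl‑directed hydrogenation of C3=C4 (sets C3) ⇐ regioselective benzoylation of the allylic C3–CH2OH of a 1‑aryl‑1,2‑dihydronaphthalene‑2,3‑dimethanol.
- That diol ⇐ reductive removal of two camphorsultam auxiliaries from a 1‑aryl‑1,2‑dihydronaphthalene‑2,3‑dicarboxylic bis‑imide ⇐ oxidative β,β′‑dimerisation and ring closure of two molecules of one N‑sinapoyl sultam (C2–C3 bond, then C1–C8a bond; sets C1 and C2).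
- Enabling feature: the target is two identical 4‑hydroxy‑3,5‑dimethoxyphenyl–C3 halves (fused ring + C4, C3, C3–CH2; pendant ring + C1, C2, C2–CH2) joined at C2–C3 and C1–C8a. The free OH para to each side chain (C7–OH para to C4a; pendant 4‑OH para to the C1 attachment) allows phenoxyl‑radical and quinone‑methide chemistry, and the OMe groups on both carbons ortho to each OH block every other coupling site.
- Ring order: both benzene rings come preformed from sinapic acid; the carbocycle C1–C2–C3–C4–C4a–C8a is the only skeletal ring made and is closed last, in the key step.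

Key step: step 4

Assumption 1: the (2R)‑bornane‑10,2‑sultam is taken, by analogy with sultam‑directed reactions of α‑acyl radicals and enolates, to lead to the (1R,2S) dimer; if the sense is opposite, the equally available (2S)‑sultam is used and nothing else changes.
Assumption 2: the target is drawn as the free hydrogen sulfate; it is carried as the sodium salt and brought to the acid form only in the last work‑up.

**Step 1**
Reactants: 1 sinapic acid
Product: 2 4‑O‑acetylsinapic acid
Conditions: Ac2O, pyridine, DMAP (cat.), rt; then H2O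
Reagents that add atoms: acetic anhydride CC(=O)OC(C)=O
Why: Phenol acetylation (nucleophilic acyl substitution) masks the only nucleophile that would compete in the acylation of step 2, and the mixed anhydride formed at the carboxyl group is hydrolysed in the aqueous work‑up.

**Step 2**
Reactants: 2 4‑O‑acetylsinapic acid, 3 (2R)‑bornane‑10,2‑sultam
Product: 5 N‑(4‑O‑acetylsinapoyl)‑(2R)‑bornane‑10,2‑sultam, via acid chloride 4 (not isolated)
Conditions: (COCl)2, DMF (cat.), CH2Cl2, 0 °C to rt, evaporate; then 3, NaH, THF, 0 °C to rt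
Reagents that add atoms: none
Why: Vilsmeier‑catalysed acid chloride formation followed by N‑acylation of the sodium salt of the sultam is the standard way to attach this auxiliary; the E alkene is untouched and no stereocentre is formed.

**Step 3**
Reactants: 5 N‑(4‑O‑acetylsinapoyl)‑(2R)‑bornane‑10,2‑sultam
Product: 6 N‑sinapoyl‑(2R)‑bornane‑10,2‑sultam
Conditions: pyrrolidine (1.2 equiv), CH2Cl2, 0 °C to rt
Reagents that add atoms: none
Why: Aminolysis of the aryl acetate should be much faster than attack on the hindered, conjugated N‑enoyl sultam, so the free 4‑OH needed for phenol oxidation is released selectively.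

**Step 4**
Reactants: 6 N‑sinapoyl‑(2R)‑bornane‑10,2‑sultam (2 molecules)
Product: 9 (1R,2S)‑7‑hydroxy‑1‑(4‑hydroxy‑3,5‑dimethoxyphenyl)‑6,8‑dimethoxy‑1,2‑dihydronaphthalene‑2,3‑dicarbonyl bis[(2R)‑bornane‑10,2‑sultam], via bis(quinone methide) 7 (not isolated), via mono(quinone methide) 8 (not isolated)
Conditions: FeCl3·6H2O (2.2 equiv), acetone–H2O 9:1, N2, dark, 0 °C to rt; chromatography or crystallisation to remove the minor diastereomer
Reagents that add atoms: none
Why: Oxidative phenol coupling of the sinapate type (the FeCl3 dimerisation that turns sinapic acid and its esters into 1‑aryl‑1,2‑dihydronaphthalene‑2,3‑dicarboxylic (thomasidioic) derivatives, here with an N‑acyl chiral auxiliary as in known auxiliary‑controlled phenol oxidations): Fe(III) oxidises each phenol of 6 to a phenoxyl radical with spin density on the β‑carbon, and because both ring carbons ortho to the oxygen carry OMe, β–5 and 5–5 coupling are impossible and β,β′‑coupling should give bis(quinone methide) 7, forming the C2–C3 bond. The carbon that becomes C2 is set in this radical–radical coupling by the sultam, whose anti C=O/SO2 conformation leaves one face of the α‑acyl radical open; the (2R)‑sultam is taken to give the (S) centre, and the wrong‑sense dimer is a diastereomer that can be removed by chromatography or crystallisation. One quinone methide of 7 then loses its acidic α‑hydrogen and rearomatises to the (E)‑cinnamoyl phenol 8, which turns that ring from an electrophile into a nucleophile. Its ring carbon ortho to the side chain (ortho and para to OMe) adds to the methide carbon of the remaining quinone methide in a 6‑exo‑trig intramolecular 1,6‑addition (Friedel–Crafts alkylation), which closes the carbocycle C1–C2–C3–C4–C4a–C8a at the C1–C8a bond and rearomatises the pendant ring. C1 is set in this closure by the adjacent C2 centre: the aryl group takes the pseudoaxial position anti to the C2 acyl group and away from the peri C8–OMe, which gives the trans‑1,2 (1R,2S) product, the same relative configuration as in thomasidioic acid. The step needs ring closure to win over capture of the quinone methide by water, which the tethered electron‑rich arene and the Lewis‑acidic iron medium should secure, and it needs no regiocontrol in the closure because the two ortho carbons of the symmetric syringyl ring are equivalent.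

**Step 5**
Reactants: 9 bis‑sultam imide (both phenols free)
Product: 10 bis(tert‑butyldimethylsilyl) ether of 9
Conditions: TBSCl (3 equiv), imidazole, DMF, rt
Reagents that add atoms: tert‑butyldimethylsilyl chloride CC(C)(C)[Si](C)(C)Cl
Why: Standard silylation of hindered phenols under non‑epimerising conditions protects both ArOH against acylation and sulfation later, survives hydride reduction and hydrogenation, and is removable with K2CO3/MeOH.

**Step 6**
Reactants: 10 bis(silyl ether) bis‑sultam imide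
Product: 11 [(1R,2S)‑7‑(TBS‑oxy)‑1‑(4‑(TBS‑oxy)‑3,5‑dimethoxyphenyl)‑6,8‑dimethoxy‑1,2‑dihydronaphthalene‑2,3‑diyl]dimethanol
Conditions: DIBAL‑H (6 equiv), CH2Cl2, −78 to 0 °C; aq. sodium potassium tartrate
Reagents that add atoms: none
Why: Reductive cleavage of N‑acyl sultams by hydride: excess DIBAL‑H should take both the saturated and the conjugated imide through the aldehyde to the primary alcohol by 1,2‑addition without touching the styrene double bond, the aryl silyl ethers or either stereocentre, and it returns the auxiliary 3.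

**Step 7**
Reactants: 11 diol
Product: 12 C3‑(benzoyloxymethyl) C2‑(hydroxymethyl) dihydronaphthalene (mono‑benzoate of 11)
Conditions: BzCl (1.05 equiv), 2,4,6‑collidine, CH2Cl2, −78 to −40 °C
Reagents that add atoms: benzoyl chloride O=C(Cl)c1ccccc1
Why: Kinetic regioselective acylation of the less hindered primary alcohol: the allylic CH2OH on sp2 C3 is flanked only by the vinylic C4–H, whereas the CH2OH on C2 sits between C1 (aryl) and C3, so monobenzoylation should occur at C3–CH2OH and leave C2–CH2OH free as directing group and sulfation site.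

**Step 8**
Reactants: 12 mono‑benzoate
Product: 13 (1R,2S,3S)‑tetralin mono‑benzoate (C2–CH2OH free)
Conditions: [Ir(cod)(PCy3)(py)]PF6 (5 mol%), H2 (1 atm), CH2Cl2, rt
Reagents that add atoms: none
Why: Hydroxyl‑directed homogeneous hydrogenation: the homoallylic C2–CH2OH binds the cationic iridium and both hydrogens are delivered to the face of C3=C4 on which this group stands, so the new C3–H is cis to the C2 arm and the C3–CH2OBz arm trans to it (3S), the all‑trans arrangement.

**Step 9**
Reactants: 13 tetralin mono‑alcohol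
Product: 14 sodium salt of the C2‑CH2 sulfate monoester of 13
Conditions: SO3·pyridine (3 equiv), pyridine, rt; then aq. NaHCO3
Reagents that add atoms: sulfur trioxide–pyridine complex O=S(=O)([O-])[n+]1ccccc1; sodium hydrogen carbonate [Na+].OC([O-])=O
Why: O‑sulfation with SO3·pyridine (standard sulfate monoester synthesis) can only occur at C2–CH2OH, since both phenols are silylated and the C3 arm is an ester, and the bicarbonate work‑up gives the stable sodium salt.

**Step 10**
Reactants: 14 protected sulfate sodium salt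
Product: 15 target, (1R,2S,3S)‑lyoniresinol‑type 2‑CH2 hydrogen sulfate
Conditions: K2CO3 (3 equiv), degassed MeOH, 0 °C to rt; then cold 1 M HCl to pH 1–2, C18 desalting, lyophilisation
Reagents that add atoms: none
Why: Base‑mediated methanolysis removes the benzoate (transesterification) and both phenolic silyl ethers while the sulfate monoester anion is inert to base, and cold acidification gives the free hydrogen sulfate without touching a stereocentre.

**Compound list**

1 | sinapic acid | COc1cc(/C=C/C(=O)O)cc(OC)c1O | starting material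
2 | 4‑O‑acetylsinapic acid | COc1cc(/C=C/C(=O)O)cc(OC)c1OC(C)=O | intermediate
3 | (2R)‑bornane‑10,2‑sultam [(1S)‑(−)‑2,10‑camphorsultam] | CC1(C)[C@@H]2CC[C@]13CS(=O)(=O)N[C@@H]3C2 | starting material
4 | 4‑O‑acetylsinapoyl chloride | COc1cc(/C=C/C(=O)Cl)cc(OC)c1OC(C)=O | intermediate
5 | N‑(4‑O‑acetylsinapoyl)‑(2R)‑bornane‑10,2‑sultam | COc1cc(/C=C/C(=O)N2[C@@H]3C[C@H]4CC[C@]3(CS2(=O)=O)C4(C)C)cc(OC)c1OC(C)=O | intermediate
6 | N‑sinapoyl‑(2R)‑bornane‑10,2‑sultam | COc1cc(/C=C/C(=O)N2[C@@H]3C[C@H]4CC[C@]3(CS2(=O)=O)C4(C)C)cc(OC)c1O | intermediate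
7 | (2S,3S)‑2,3‑bis[(3,5‑dimethoxy‑4‑oxocyclohexa‑2,5‑dien‑1‑ylidene)methyl]butanedioyl bis‑sultam imide | O=C1C(OC)=CC(=C[C@H](C(=O)N2[C@@H]3C[C@H]4CC[C@]3(CS2(=O)=O)C4(C)C)[C@H](C=C2C=C(OC)C(=O)C(OC)=C2)C(=O)N2[C@@H]3C[C@H]4CC[C@]3(CS2(=O)=O)C4(C)C)C=C1OC | intermediate
8 | (S,E)‑2‑(4‑hydroxy‑3,5‑dimethoxybenzylidene)‑3‑[(3,5‑dimethoxy‑4‑oxocyclohexa‑2,5‑dien‑1‑ylidene)methyl]butanedioyl bis‑sultam imide | COc1cc(/C=C(/C(=O)N2[C@@H]3C[C@H]4CC[C@]3(CS2(=O)=O)C4(C)C)[C@H](C=C2C=C(OC)C(=O)C(OC)=C2)C(=O)N2[C@@H]3C[C@H]4CC[C@]3(CS2(=O)=O)C4(C)C)cc(OC)c1O | intermediate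
9 | (1R,2S)‑7‑hydroxy‑1‑(4‑hydroxy‑3,5‑dimethoxyphenyl)‑6,8‑dimethoxy‑1,2‑dihydronaphthalene‑2,3‑dicarbonyl bis[(2R)‑bornane‑10,2‑sultam] | COc1cc([C@@H]2c3c(cc(OC)c(O)c3OC)C=C(C(=O)N4[C@@H]5C[C@H]6CC[C@]5(CS4(=O)=O)C6(C)C)[C@H]2C(=O)N4[C@@H]5C[C@H]6CC[C@]5(CS4(=O)=O)C6(C)C)cc(OC)c1O | intermediate
10 | bis(TBS ether) of 9 | COc1cc([C@@H]2c3c(cc(OC)c(O[Si](C)(C)C(C)(C)C)c3OC)C=C(C(=O)N4[C@@H]5C[C@H]6CC[C@]5(CS4(=O)=O)C6(C)C)[C@H]2C(=O)N4[C@@H]5C[C@H]6CC[C@]5(CS4(=O)=O)C6(C)C)cc(OC)c1O[Si](C)(C)C(C)(C)C | intermediate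
11 | (1R,2S)‑bis(TBS)‑protected 1‑aryl‑1,2‑dihydronaphthalene‑2,3‑dimethanol | COc1cc([C@@H]2c3c(cc(OC)c(O[Si](C)(C)C(C)(C)C)c3OC)C=C(CO)[C@H]2CO)cc(OC)c1O[Si](C)(C)C(C)(C)C | intermediate
12 | (1R,2S)‑C3‑CH2 benzoate of 11 | COc1cc([C@@H]2c3c(cc(OC)c(O[Si](C)(C)C(C)(C)C)c3OC)C=C(COC(=O)c4ccccc4)[C@H]2CO)cc(OC)c1O[Si](C)(C)C(C)(C)C | intermediate
13 | (1R,2S,3S)‑tetralin, C3‑CH2 benzoate, C2‑CH2OH free, phenols as TBS ethers | COc1cc([C@@H]2c3c(cc(OC)c(O[Si](C)(C)C(C)(C)C)c3OC)C[C@H](COC(=O)c4ccccc4)[C@H]2CO)cc(OC)c1O[Si](C)(C)C(C)(C)C | intermediate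
14 | sodium (1R,2S,3S)‑C2‑CH2 sulfate of 13 | COc1cc([C@@H]2c3c(cc(OC)c(O[Si](C)(C)C(C)(C)C)c3OC)C[C@H](COC(=O)c4ccccc4)[C@H]2COS(=O)(=O)[O-])cc(OC)c1O[Si](C)(C)C(C)(C)C.[Na+] | intermediate
15 | CNP0111670.1, [(1R,2S,3S)‑7‑hydroxy‑1‑(4‑hydroxy‑3,5‑dimethoxyphenyl)‑3‑(hydroxymethyl)‑6,8‑dimethoxy‑1,2,3,4‑tetrahydronaphthalen‑2‑yl]methyl hydrogen sulfate | COc1cc([C@@H]2c3c(cc(OC)c(O)c3OC)C[C@H](CO)[C@H]2COS(=O)(=O)O)cc(OC)c1O | target

**Total step count:** 10
**Longest linear sequence:** 10 steps (1 to 15)

**Steps most likely to fail**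

Step 4. What may go wrong: low face selectivity in the radical–radical coupling, slow β,β′‑coupling between two bulky imides, and capture of the quinone methide by water or a further radical (oligomerisation) before the ring closes. Fallback (resolution in place of auxiliary control; sets out from 1, returns at 11): oxidation of sinapic acid 1 itself with FeCl3 in aqueous acetone, the parent reaction without auxiliary, should give racemic trans‑thomasidioic acid F1. Preparative chiral‑phase chromatography (SFC, polysaccharide phase, CO2/MeOH with an acid modifier) separates the enantiomers and gives (1R,2S)‑thomasidioic acid F2. TBSCl/imidazole in DMF silylates both phenols and both carboxyl groups to the tetrakis(silyl) derivative F3, and DIBAL‑H (CH2Cl2, −78 to 0 °C) reduces the two silyl esters to diol 11.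

Step 7. What may go wrong: acylation of the wrong hydroxyl, double acylation, or benzoate migration between the 1,4‑related oxygens. Fallback (chemoselective allylic substitution in place of steric discrimination; sets out from 11, returns at 12): 1,1′‑sulfonyldiimidazole/NaH (THF, 0 °C) closes the 1,4‑diol to the seven‑membered cyclic sulfate F4. Tetrabutylammonium benzoate (THF, rt) opens it by SN2 attack at the allylic CH2 on C3, far faster than at the β‑branched saturated CH2 on C2, to give the benzoate sulfate monoester F5 as its tetrabutylammonium salt. Catalytic H2SO4 with one equivalent of water in THF then hydrolyses the sulfate monoester to 12.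

Step 8. What may go wrong: hydrogen delivery to the face opposite to the directing hydroxyl through a non‑directed background pathway, or catalyst deactivation before the hindered trisubstituted styrene reacts. Fallback (thermodynamic control at the diester level in place of directed delivery; sets out from 9, returns at 13): NaOMe/MeOH converts 9 into dimethyl (1R,2S)‑thomasidioate F6 with release of the sultam. H2 over Pd/C (EtOAc) gives the tetralin diester, expected mainly as the 2,3‑cis isomer F7 from addition anti to the C2 ester. NaOMe in refluxing MeOH equilibrates the enolisable C3 centre to the all‑trans diester F8; C1 is not enolisable and C2 already sits trans to the C1 aryl group. TBSCl/imidazole gives the bis(silyl ether) F9, DIBAL‑H gives the saturated diol F10, and benzoylation as in step 7 (BzCl, collidine, −78 °C) at the less hindered C3–CH2OH gives 13.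

**Further compounds**

F1 | step 4 | racemic trans‑thomasidioic acid | COc1cc([C@@H]2c3c(cc(OC)c(O)c3OC)C=C(C(=O)O)[C@H]2C(=O)O)cc(OC)c1O.COc1cc([C@H]2c3c(cc(OC)c(O)c3OC)C=C(C(=O)O)[C@@H]2C(=O)O)cc(OC)c1O
F2 | step 4 | (1R,2S)‑thomasidioic acid | COc1cc([C@@H]2c3c(cc(OC)c(O)c3OC)C=C(C(=O)O)[C@H]2C(=O)O)cc(OC)c1O
F3 | step 4 | (1R,2S)‑thomasidioic acid bis(TBS ether) bis(TBS ester) | COc1cc([C@@H]2c3c(cc(OC)c(O[Si](C)(C)C(C)(C)C)c3OC)C=C(C(=O)O[Si](C)(C)C(C)(C)C)[C@H]2C(=O)O[Si](C)(C)C(C)(C)C)cc(OC)c1O[Si](C)(C)C(C)(C)C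
F4 | step 7 | seven‑membered cyclic sulfate of diol 11 | COc1cc([C@@H]2c3c(cc(OC)c(O[Si](C)(C)C(C)(C)C)c3OC)C=C4COS(=O)(=O)OC[C@@H]24)cc(OC)c1O[Si](C)(C)C(C)(C)C
F5 | step 7 | tetrabutylammonium salt of the C2‑CH2 sulfate of 12 | COc1cc([C@@H]2c3c(cc(OC)c(O[Si](C)(C)C(C)(C)C)c3OC)C=C(COC(=O)c4ccccc4)[C@H]2COS(=O)(=O)[O-])cc(OC)c1O[Si](C)(C)C(C)(C)C.CCCC[N+](CCCC)(CCCC)CCCC
F6 | step 8 | dimethyl (1R,2S)‑thomasidioate | COc1cc([C@@H]2c3c(cc(OC)c(O)c3OC)C=C(C(=O)OC)[C@H]2C(=O)OC)cc(OC)c1O
F7 | step 8 | dimethyl (1R,2S,3R)‑tetralin‑2,3‑dicarboxylate (2,3‑cis) | COc1cc([C@@H]2c3c(cc(OC)c(O)c3OC)C[C@@H](C(=O)OC)[C@H]2C(=O)OC)cc(OC)c1O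
F8 | step 8 | dimethyl (1R,2S,3S)‑tetralin‑2,3‑dicarboxylate (all‑trans) | COc1cc([C@@H]2c3c(cc(OC)c(O)c3OC)C[C@H](C(=O)OC)[C@H]2C(=O)OC)cc(OC)c1O
F9 | step 8 | bis(TBS ether) of F8 | COc1cc([C@@H]2c3c(cc(OC)c(O[Si](C)(C)C(C)(C)C)c3OC)C[C@H](C(=O)OC)[C@H]2C(=O)OC)cc(OC)c1O[Si](C)(C)C(C)(C)C
F10 | step 8 | (1R,2S,3S)‑bis(TBS)‑protected tetralin‑2,3‑dimethanol | COc1cc([C@@H]2c3c(cc(OC)c(O[Si](C)(C)C(C)(C)C)c3OC)C[C@H](CO)[C@H]2CO)cc(OC)c1O[Si](C)(C)C(C)(C)C
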